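**Strategy.** The route is built on disconnecting the C9–C11 bond. Ring B contains an allyl triad C7–C8–C9 in which C9, the carbon that must carry the four-carbon chain on the same face as the C10 methyl, is the remote terminus from a C7 oxygen. A [2,3]-Wittig shift of a 7β-propargylic ether therefore moves the chain from oxygen to the hindered β-face of C9. The same operation places the Δ7 alkene needed for the C6–C8 oxygens and leaves a C11 carbinol/alkyne that is a masked E-butenone. The precursor is the 7β-but-2-ynyl ether of trans-fused 11-nordrim-8-en-7β-ol, reached by asymmetric allylation, ring-closing metathesis and enone chemistry.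

Key step: step 12

Remark (conventions): drimane numbering is used (ring A C1–C5/C10, ring B C5–C10, chain on C9 = C11, C12, C13 and its methyl); α is the face opposite the C10 methyl. C8 in 10–13, the carbinol carbon in 7 and C11 in 19–28 are left undefined because each becomes sp2 later.

Remark (assumption): (S)-t-BuPHOX is taken to give the (S) centre in 5, as it does with 2-methylcyclohexanone-derived enol carbonates; the mirror-image ligand would be used otherwise.

**Step 1**
Reactants: 1 3-ethoxycyclohex-2-en-1-one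
Product: 2 3-ethoxy-6-methylcyclohex-2-en-1-one (racemic)
Conditions: LDA, THF, −78 °C; MeI, −78 °C → rt
Reagents that add atoms: iodomethane (CI)
Why: Kinetic α′-deprotonation of the vinylogous ester at C6 and SN2 methylation (Stork–Danheiser α′-alkylation); the new centre is racemic and becomes sp2 in step 2.

**Step 2**
Reactants: 2 3-ethoxy-6-methylcyclohex-2-en-1-one; 3 allyl chloroformate
Product: 4 allyl 4-ethoxy-2-methylcyclohexa-1,3-dien-1-yl carbonate
Conditions: LDA, TMEDA, THF, −78 °C; then 3, −78 °C
Reagents that add atoms: none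
Why: O-acylation of the tetrasubstituted α′-enolate by the chloroformate gives the allyl enol carbonate; any C-acylated β-keto ester would converge on the same product in step 3.

**Step 3**
Reactants: 4 allyl 4-ethoxy-2-methylcyclohexa-1,3-dien-1-yl carbonate
Product: 5 (S)-6-allyl-3-ethoxy-6-methylcyclohex-2-en-1-one
Conditions: Pd2(dba)3 (2.5 mol %), (S)-t-BuPHOX (6.25 mol %), toluene, 30 °C
Reagents that add atoms: none
Why: Decarboxylative asymmetric allylic alkylation (Tsuji–Trost type): Pd(0) ionises the allyl carbonate, CO2 is lost, and the PHOX-bound π-allylpalladium enolate is C-allylated on one enantioface, setting the quaternary centre that becomes C10.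

**Step 4**
Reactants: 5 (S)-6-allyl-3-ethoxy-6-methylcyclohex-2-en-1-one; 6 prenylmagnesium chloride
Product: 8 (S)-4-allyl-4-methyl-3-(2-methylbut-3-en-2-yl)cyclohex-2-en-1-one, via tertiary carbinol 7 (not isolated)
Conditions: 6 (2.5 equiv), THF, −78 → 0 °C; then 2 M aq HCl, rt
Reagents that add atoms: water (O)
Why: The allylic Grignard reagent adds 1,2 through a six-membered SE2′ transition state at its more substituted terminus, and acid hydrolysis of the enol ether with loss of the tertiary hydroxyl gives the transposed enone (Stork–Danheiser sequence); the quaternary centre is untouched.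

**Step 5**
Reactants: 8 (S)-4-allyl-4-methyl-3-(2-methylbut-3-en-2-yl)cyclohex-2-en-1-one
Product: 9 (4aS)-4a,8,8-trimethyl-4,4a,5,8-tetrahydronaphthalen-2(3H)-one
Conditions: Grubbs II (3 mol %), CH2Cl2, 40 °C
Reagents that add atoms: none
Why: Ring-closing metathesis of the two monosubstituted alkenes closes ring A as a cyclohexene (C2=C3) with loss of ethene, helped by the gem-dimethyl group.

**Step 6**
Reactants: 9 (4aS)-4a,8,8-trimethyl-4,4a,5,8-tetrahydronaphthalen-2(3H)-one
Product: 10 11-nordrima-2,5-dien-7-one (C8 epimers)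
Conditions: LDA, THF, −78 °C; MeI, −78 → 0 °C
Reagents that add atoms: iodomethane (CI)
Why: Kinetic enolate alkylation is regiospecific because C8 is the only enolisable position (C4 and C10 are quaternary, so there are no γ-hydrogens); the C8 configuration is irrelevant.

**Step 7**
Reactants: 10 11-nordrima-2,5-dien-7-one
Product: 11 11-nordrim-2-en-7-one (5α-H; C8 epimers)
Conditions: Li, NH3(l), THF, t-BuOH (1 equiv), −78 °C; NH4Cl
Reagents that add atoms: none
Why: Dissolving-metal conjugate reduction of the enone; axial protonation of the C5 carbanion on the α-face, anti to the C10 methyl, gives the trans ring fusion, and the isolated Δ2 alkene is not reduced.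

**Step 8**
Reactants: 11 11-nordrim-2-en-7-one
Product: 12 11-nordriman-7-one (C8 epimers)
Conditions: H2 (1 atm), 10 % Pd/C, EtOAc, rt
Reagents that add atoms: none
Why: Heterogeneous catalytic hydrogenation of the cis-disubstituted Δ2 alkene; the ketone is unaffected and no stereocentre is formed.

**Step 9**
Reactants: 12 11-nordriman-7-one
Product: 14 11-nordrim-8-en-7-one, via α-chloro ketone 13 (not isolated)
Conditions: SO2Cl2, CH2Cl2, 0 °C → rt; concentrate; LiBr, Li2CO3, DMF, 120 °C
Reagents that add atoms: none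
Why: Chlorination through the more substituted enol occurs at tertiary C8, and dehydrochlorination then gives the conjugated endocyclic α-methyl enone, as in the classical conversion of 2-methylcyclohexanone into 2-methylcyclohex-2-enone.

**Step 10**
Reactants: 14 11-nordrim-8-en-7-one
Product: 15 11-nordrim-8-en-7β-ol
Conditions: NaBH4, CeCl3·7H2O, MeOH, −78 → 0 °C
Reagents that add atoms: none
Why: Luche 1,2-reduction; hydride approaches C7 along the pseudoaxial α trajectory, where only 5α-H stands in the way, to give the pseudoequatorial 7β-alcohol.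

**Step 11**
Reactants: 15 11-nordrim-8-en-7β-ol; 16 1-bromobut-2-yne
Product: 17 7β-(but-2-ynyloxy)-11-nordrim-8-ene
Conditions: NaH, THF/DMF, 0 °C; 16, Bu4NI (cat.), rt
Reagents that add atoms: none
Why: Williamson etherification (SN2 at the propargylic bromide); the C7–O bond is not broken, so the 7β configuration is kept.

**Step 12**
Reactants: 17 7β-(but-2-ynyloxy)-11-nordrim-8-ene
Product: 19 9β-(1-hydroxybut-2-ynyl)-11-nordrim-7-ene, via lithiated ether 18 (not isolated)
Conditions: n-BuLi (1.5 equiv), THF, −78 → −30 °C; aq NH4Cl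
Reagents that add atoms: none
Why: n-BuLi removes a proton from the propargylic O–CH2, and the α-alkoxy propargyl anion 18 rearranges in a concerted [2,3]-Wittig shift through a five-membered envelope transition state in which C11 bonds to C9 while C7–O breaks and the alkene moves to C7=C8. The closest known reaction type is the [2,3]-Wittig rearrangement of allyl but-2-ynyl ethers, cyclohexenyl ethers included, with 1,3-transfer of chirality. No ring is closed. C9 is controlled by C7: the shift is suprafacial across the allyl unit, so the 7β-oxygen delivers C11 to the β-face of C9, cis to the C10 methyl, whereas C11 should form mainly as one epimer whose configuration is irrelevant because C11 becomes sp2 in step 20. The step needs deprotonation at O–CH2 and [2,3] over [1,2] migration; the first is secured by that site being the most acidic (flanked by alkyne and ether oxygen, no other activated C–H), the second by the propargyl-stabilised anion and by warming only as far as ring B needs to reach the boat-like shape in which the pseudoequatorial 7β C–O bond overlaps with the alkene π system.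

**Step 13**
Reactants: 19 9β-(1-hydroxybut-2-ynyl)-11-nordrim-7-ene
Product: 20 9β-(1-acetoxybut-2-ynyl)-11-nordrim-7-ene
Conditions: Ac2O, pyridine, DMAP (cat.), CH2Cl2, rt
Reagents that add atoms: acetic anhydride (CC(=O)OC(C)=O)
Why: Acylation of the secondary propargylic alcohol; the acetate protects C11–OH through the oxidations and later serves as the migrating group for enone formation.

**Step 14**
Reactants: 20 9β-(1-acetoxybut-2-ynyl)-11-nordrim-7-ene
Product: 21 9β-(1-acetoxybut-2-ynyl)-11-nordrimane-7α,8α-diol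
Conditions: OsO4 (5 mol %), NMO, acetone/H2O, rt
Reagents that add atoms: osmium tetroxide (O=[Os](=O)(=O)=O), N-methylmorpholine N-oxide (C[N+]1([O-])CCOCC1), water (O)
Why: Upjohn syn-dihydroxylation of the trisubstituted Δ7 alkene from the α-face, the β-face being shielded by the axial C10 methyl and the 9β chain, which fixes 8α-OH/8β-CH3; the alkyne reacts far more slowly.

**Step 15**
Reactants: 21 9β-(1-acetoxybut-2-ynyl)-11-nordrimane-7α,8α-diol
Product: 22 9β-(1-acetoxybut-2-ynyl)-8α-hydroxy-11-nordriman-7-one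
Conditions: IBX, DMSO, rt
Reagents that add atoms: none
Why: IBX oxidises the secondary axial 7α-alcohol of the diol to the ketone without glycol cleavage, leaves the tertiary 8-OH, and removes the wrong C7 configuration.

**Step 16**
Reactants: 22 9β-(1-acetoxybut-2-ynyl)-8α-hydroxy-11-nordriman-7-one
Product: 23 9β-(1-acetoxybut-2-ynyl)-7,8α-bis(triethylsilyloxy)-11-nordrim-6-ene
Conditions: TESOTf (3 equiv), Et3N, CH2Cl2, −78 → 0 °C
Reagents that add atoms: triethylsilyl trifluoromethanesulfonate (CC[Si](CC)(CC)OS(=O)(=O)C(F)(F)F)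
Why: Soft enolisation can only go towards C6 because C8 is fully substituted, giving the Δ6 silyl enol ether, and the tertiary 8-OH is silylated in the same operation, which later keeps O8 away from the gold-activated alkyne.

**Step 17**
Reactants: 23 9β-(1-acetoxybut-2-ynyl)-7,8α-bis(triethylsilyloxy)-11-nordrim-6-ene
Product: 26 9β-(1-acetoxybut-2-ynyl)-6α-hydroxy-8α-(triethylsilyloxy)-11-nordriman-7-one, via silyloxy epoxide 24 (not isolated), via 6α-silyloxy ketone 25 (not isolated)
Conditions: mCPBA, NaHCO3, CH2Cl2, −20 → 0 °C; then MeOH, PPTS, 0 °C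
Reagents that add atoms: 3-chloroperoxybenzoic acid (OOC(=O)c1cccc(Cl)c1)
Why: Rubottom oxidation; epoxidation on the α-face (the β-face carries the axial methyls on C4, C8 and C10) and ring opening with 1,4-silyl shift give the equatorial 6α-silyloxy ketone, whose secondary TES ether is methanolysed selectively beside the hindered tertiary one.

**Step 18**
Reactants: 26 9β-(1-acetoxybut-2-ynyl)-6α-hydroxy-8α-(triethylsilyloxy)-11-nordriman-7-one
Product: 27 6α-acetoxy-9β-(1-acetoxybut-2-ynyl)-8α-(triethylsilyloxy)-11-nordriman-7-one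
Conditions: Ac2O, pyridine, DMAP (cat.), CH2Cl2, 0 °C → rt
Reagents that add atoms: acetic anhydride (CC(=O)OC(C)=O)
Why: Acetylation of the only free hydroxyl, the secondary α-ketol OH, with the equatorial 6α configuration (also the thermodynamic one) retained.

**Step 19**
Reactants: 27 6α-acetoxy-9β-(1-acetoxybut-2-ynyl)-8α-(triethylsilyloxy)-11-nordriman-7-one
Product: 28 6α-acetoxy-9β-(1-acetoxybut-2-ynyl)-8α-(triethylsilyloxy)-11-nordriman-7β-ol
Conditions: NaBH4, CeCl3·7H2O, MeOH/THF, −78 → −40 °C; AcOH quench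
Reagents that add atoms: none
Why: Borohydride reduction with axial attack on C7 from the α-face, the β-face being blocked by the axial 8β-methyl, gives the equatorial 7β-alcohol; low temperature and an acidic quench suppress acetyl migration and spare the esters.

**Step 20**
Reactants: 28 6α-acetoxy-9β-(1-acetoxybut-2-ynyl)-8α-(triethylsilyloxy)-11-nordriman-7β-ol
Product: 30 6α-acetoxy-9β-[(E)-3-oxobut-1-enyl]-8α-(triethylsilyloxy)-11-nordriman-7β-ol, via allenyl acetate 29 (not isolated)
Conditions: Ph3PAuNTf2 (2 mol %), wet butan-2-one, rt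
Reagents that add atoms: none
Why: Gold(I)-catalysed 3,3-acyloxy shift of the propargylic acetate to the allenyl acetate and its hydrolysis (a Meyer–Schuster-type rearrangement of a propargylic ester) give the E-enone with the carbonyl at C13 and erase C11; O8 is silylated and the Δ7 alkene is gone, so neither hydroalkoxylation nor enyne cycloisomerisation can compete.

**Step 21**
Reactants: 30 6α-acetoxy-9β-[(E)-3-oxobut-1-enyl]-8α-(triethylsilyloxy)-11-nordriman-7β-ol
Product: 31 6α-acetoxy-9β-[(E)-3-oxobut-1-enyl]-11-nordrimane-7β,8α-diol (CNP0136046.1)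
Conditions: HF·pyridine, pyridine/THF, 0 °C → rt
Reagents that add atoms: none
Why: Fluoride cleavage of the tertiary silyl ether under mildly acidic conditions, which avoid acetyl migration from O6 to O7 and leave the enone untouched.

**Compound list**
1 | 3-ethoxycyclohex-2-en-1-one | CCOC1=CC(=O)CCC1 | starting material
2 | 3-ethoxy-6-methylcyclohex-2-en-1-one (racemic) | CCOC1=CC(=O)C(C)CC1 | intermediate
3 | allyl chloroformate | C=CCOC(=O)Cl | starting material
4 | allyl 4-ethoxy-2-methylcyclohexa-1,3-dien-1-yl carbonate | CCOC1=CC(OC(=O)OCC=C)=C(C)CC1 | intermediate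
5 | (S)-6-allyl-3-ethoxy-6-methylcyclohex-2-en-1-one | CCOC1=CC(=O)[C@](C)(CC=C)CC1 | intermediate
6 | prenylmagnesium chloride (3-methylbut-2-enylmagnesium chloride, THF solution) | CC(C)=CC[Mg]Cl | starting material
7 | (6S)-6-allyl-3-ethoxy-6-methyl-1-(2-methylbut-3-en-2-yl)cyclohex-2-en-1-ol (carbinol epimers) | CCOC1=CC(O)(C(C)(C)C=C)[C@](C)(CC=C)CC1 | intermediate
8 | (S)-4-allyl-4-methyl-3-(2-methylbut-3-en-2-yl)cyclohex-2-en-1-one | O=C1C=C(C(C)(C)C=C)[C@](C)(CC=C)CC1 | intermediate
9 | (4aS)-4a,8,8-trimethyl-4,4a,5,8-tetrahydronaphthalen-2(3H)-one (11,12-dinordrima-2,5-dien-7-one) | O=C1C=C2C(C)(C)C=CC[C@]2(C)CC1 | intermediate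
10 | 11-nordrima-2,5-dien-7-one (10β-CH3; C8 epimers) | O=C1C=C2C(C)(C)C=CC[C@]2(C)CC1C | intermediate
11 | 11-nordrim-2-en-7-one (5α-H, 10β-CH3; C8 epimers) | O=C1C[C@H]2C(C)(C)C=CC[C@]2(C)CC1C | intermediate
12 | 11-nordriman-7-one (5α-H, 10β-CH3; C8 epimers) | O=C1C[C@H]2C(C)(C)CCC[C@]2(C)CC1C | intermediate
13 | 8-chloro-11-nordriman-7-one (C8 epimers) | O=C1C[C@H]2C(C)(C)CCC[C@]2(C)CC1(C)Cl | intermediate
14 | 11-nordrim-8-en-7-one | O=C1C[C@H]2C(C)(C)CCC[C@]2(C)C=C1C | intermediate
15 | 11-nordrim-8-en-7β-ol | O[C@H]1C[C@H]2C(C)(C)CCC[C@]2(C)C=C1C | intermediate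
16 | 1-bromobut-2-yne | CC#CCBr | starting material
17 | 7β-(but-2-ynyloxy)-11-nordrim-8-ene | CC#CCO[C@H]1C[C@H]2C(C)(C)CCC[C@]2(C)C=C1C | intermediate
18 | 7β-(1-lithiobut-2-ynyloxy)-11-nordrim-8-ene | CC#CC([Li])O[C@H]1C[C@H]2C(C)(C)CCC[C@]2(C)C=C1C | intermediate
19 | 9β-(1-hydroxybut-2-ynyl)-11-nordrim-7-ene (C11 undefined) | CC#CC(O)[C@H]1C(C)=CC[C@H]2C(C)(C)CCC[C@@]21C | intermediate
20 | 9β-(1-acetoxybut-2-ynyl)-11-nordrim-7-ene | CC#CC(OC(C)=O)[C@H]1C(C)=CC[C@H]2C(C)(C)CCC[C@@]21C | intermediate
21 | 9β-(1-acetoxybut-2-ynyl)-11-nordrimane-7α,8α-diol | CC#CC(OC(C)=O)[C@H]1[C@](C)(O)[C@H](O)C[C@H]2C(C)(C)CCC[C@@]21C | intermediate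
22 | 9β-(1-acetoxybut-2-ynyl)-8α-hydroxy-11-nordriman-7-one | CC#CC(OC(C)=O)[C@H]1[C@](C)(O)C(=O)C[C@H]2C(C)(C)CCC[C@@]21C | intermediate
23 | 9β-(1-acetoxybut-2-ynyl)-7,8α-bis(triethylsilyloxy)-11-nordrim-6-ene | CC#CC(OC(C)=O)[C@H]1[C@](C)(O[Si](CC)(CC)CC)C(O[Si](CC)(CC)CC)=C[C@H]2C(C)(C)CCC[C@@]21C | intermediate
24 | 9β-(1-acetoxybut-2-ynyl)-6α,7α-epoxy-7β,8α-bis(triethylsilyloxy)-11-nordrimane | CC#CC(OC(C)=O)[C@H]1[C@](C)(O[Si](CC)(CC)CC)[C@]3(O[Si](CC)(CC)CC)O[C@@H]3[C@H]2C(C)(C)CCC[C@@]21C | intermediate
25 | 9β-(1-acetoxybut-2-ynyl)-6α,8α-bis(triethylsilyloxy)-11-nordriman-7-one | CC#CC(OC(C)=O)[C@H]1[C@](C)(O[Si](CC)(CC)CC)C(=O)[C@H](O[Si](CC)(CC)CC)[C@H]2C(C)(C)CCC[C@@]21C | intermediate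
26 | 9β-(1-acetoxybut-2-ynyl)-6α-hydroxy-8α-(triethylsilyloxy)-11-nordriman-7-one | CC#CC(OC(C)=O)[C@H]1[C@](C)(O[Si](CC)(CC)CC)C(=O)[C@H](O)[C@H]2C(C)(C)CCC[C@@]21C | intermediate
27 | 6α-acetoxy-9β-(1-acetoxybut-2-ynyl)-8α-(triethylsilyloxy)-11-nordriman-7-one | CC#CC(OC(C)=O)[C@H]1[C@](C)(O[Si](CC)(CC)CC)C(=O)[C@H](OC(C)=O)[C@H]2C(C)(C)CCC[C@@]21C | intermediate
28 | 6α-acetoxy-9β-(1-acetoxybut-2-ynyl)-8α-(triethylsilyloxy)-11-nordriman-7β-ol | CC#CC(OC(C)=O)[C@H]1[C@](C)(O[Si](CC)(CC)CC)[C@@H](O)[C@H](OC(C)=O)[C@H]2C(C)(C)CCC[C@@]21C | intermediate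
29 | 6α-acetoxy-9β-(3-acetoxybuta-1,2-dienyl)-8α-(triethylsilyloxy)-11-nordriman-7β-ol | CC(OC(C)=O)=C=C[C@H]1[C@](C)(O[Si](CC)(CC)CC)[C@@H](O)[C@H](OC(C)=O)[C@H]2C(C)(C)CCC[C@@]21C | intermediate
30 | 6α-acetoxy-9β-[(E)-3-oxobut-1-enyl]-8α-(triethylsilyloxy)-11-nordriman-7β-ol | CC(=O)/C=C/[C@H]1[C@](C)(O[Si](CC)(CC)CC)[C@@H](O)[C@H](OC(C)=O)[C@H]2C(C)(C)CCC[C@@]21C | intermediate
31 | 6α-acetoxy-9β-[(E)-3-oxobut-1-enyl]-11-nordrimane-7β,8α-diol (CNP0136046.1) | CC(=O)/C=C/[C@H]1[C@](C)(O)[C@@H](O)[C@H](OC(C)=O)[C@H]2C(C)(C)CCC[C@@]21C | target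

**Step count.** 21 steps in total; the longest linear sequence is 21 steps (1 → 31), with 3, 6 and 16 entering as commercial reagents.

**Steps most likely to fail**

Step 12. The 7β C–O bond is pseudoequatorial in the resting half-chair of ring B, so the rearrangement may be slow enough for [1,2]-migration or decomposition of the anion to compete. The fallback makes the carbanion without a base and attaches the alkyne afterwards. It sets out from alcohol 15: alkylation with KH and iodomethyl(tributyl)stannane would give 7β-(tributylstannylmethoxy)-11-nordrim-8-ene F1. Tin–lithium exchange (n-BuLi, THF, −78 °C) then triggers the Still variant of the rearrangement, whose unstabilised carbanion shifts at −78 °C, to give drim-7-en-11-ol F2. Dess–Martin oxidation would give drim-7-en-11-al F3, used at once, and addition of prop-1-ynylmagnesium bromide at −78 °C comes back to the route at 19.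

Step 4. The Grignard reagent may bond through its unsubstituted terminus, or the very congested adduct may revert, so that the C4–C5 bond is not formed with the 1,1-dimethylallyl connectivity. The fallback forms that bond by conjugate addition and sets out from 5. DIBAL-H reduction would give 6-allyl-3-ethoxy-6-methylcyclohex-2-en-1-ol F4, and dilute acid would convert it into (S)-4-allyl-4-methylcyclohex-2-en-1-one F5. LDA/MeI would give 4-allyl-4,6-dimethylcyclohex-2-en-1-one F6. Hosomi–Sakurai addition of trimethyl(3-methylbut-2-enyl)silane with TiCl4 (γ-attack, expected mainly anti to the allyl group, with separation of the minor isomer) would give 4-allyl-4,6-dimethyl-3-(2-methylbut-3-en-2-yl)cyclohexan-1-one F7, with the new group cis to the C4 methyl. Ring-closing metathesis of F7 comes back to the route at 11.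

Step 19. Reduction of the hindered α-acetoxy ketone may be slow, may attack the wrong face, or may be followed by acetyl migration from O6 to O7. The fallback reverses the order and delivers hydride internally, setting out from hydroxy ketone 26. Me4NBH(OAc)3 in MeCN/AcOH at −20 °C (hydroxyl-directed reduction through the borohydride bound to the 6α-OH) would give 9β-(1-acetoxybut-2-ynyl)-8α-(triethylsilyloxy)-11-nordrimane-6α,7β-diol F8. Selective acetylation of the less hindered 6-OH (AcCl, 2,4,6-collidine, CH2Cl2, −78 °C; the 7-OH is flanked by the fully substituted C8) comes back to the route at 28.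

**Further compounds**
F1 | step 12 | 7β-(tributylstannylmethoxy)-11-nordrim-8-ene | CCCC[Sn](CCCC)(CCCC)CO[C@H]1C[C@H]2C(C)(C)CCC[C@]2(C)C=C1C
F2 | step 12 | drim-7-en-11-ol | OC[C@H]1C(C)=CC[C@H]2C(C)(C)CCC[C@@]21C
F3 | step 12 | drim-7-en-11-al | O=C[C@H]1C(C)=CC[C@H]2C(C)(C)CCC[C@@]21C
F4 | step 4 | 6-allyl-3-ethoxy-6-methylcyclohex-2-en-1-ol (6S; carbinol epimers) | CCOC1=CC(O)[C@](C)(CC=C)CC1
F5 | step 4 | (S)-4-allyl-4-methylcyclohex-2-en-1-one | O=C1C=C[C@](C)(CC=C)CC1
F6 | step 4 | 4-allyl-4,6-dimethylcyclohex-2-en-1-one (4R; C6 epimers) | O=C1C=C[C@](C)(CC=C)CC1C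
F7 | step 4 | 4-allyl-4,6-dimethyl-3-(2-methylbut-3-en-2-yl)cyclohexan-1-one (C3 group cis to C4 methyl; C6 epimers) | O=C1C[C@@H](C(C)(C)C=C)[C@](C)(CC=C)CC1C
F8 | step 19 | 9β-(1-acetoxybut-2-ynyl)-8α-(triethylsilyloxy)-11-nordrimane-6α,7β-diol | CC#CC(OC(C)=O)[C@H]1[C@](C)(O[Si](CC)(CC)CC)[C@@H](O)[C@H](O)[C@H]2C(C)(C)CCC[C@@]21C
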